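**Plan** (locants are those of isochroman-1-one: C1 lactone carbonyl, O2, C3 lactol carbon, C4 methine, C4a–C8a arene)

- Retrosynthesis: (a) remove three benzyl ethers; (b) cut C4–C3 of the lactone ring to give an acyclic mixed anhydride of a 2-vinylbenzoic acid and an (aroyloxy)acetic acid; (c) cut the anhydride C–O bond; (d) cut the glycolate O–CH2 bond and take both arenes back to one aldehyde made from 4,5-dimethylresorcinol.
- Enabling feature: C3 carries the ring oxygen O2 of an aryl carboxylate and a hydroxyl group, so the lactol ring (C1, O2, C3, C4, C4a, C8a) is the arrested tetrahedral adduct of a C4 nucleophile with an acyl group hung on the C1 carboxylate. C4 is a methyl-bearing benzylic carbon ortho to that carboxyl, so hydrocupration of a vinyl group can make it both nucleophilic and stereogenic.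
- Forward: formylation; five steps to the vinyl acid; four steps to the glycolic acid; mixed anhydride; copper hydride cyclisation closes the lactone ring, the only ring made in the route; hydrogenolysis.
- Stereochemistry: C4 from the chiral bisphosphine on copper in the hydrocupration; C3 follows by lactol equilibration.

Key step: step 12

Remark 1: the lactol carbon C3 is taken to equilibrate through the ring-opened keto acid and to rest in the (3R) form of the target, with the hydroxyl axial (anomeric effect) and trans to the pseudoaxial C4 methyl group and the acyloxymethyl group equatorial, so only C4 has to be set by a reagent.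

Remark 2: (S,S)-Ph-BPE is written as the ligand enantiomer assumed to place copper on the face of the vinyl group that leads to (4S); if the sense of induction were the opposite, (R,R)-Ph-BPE would be used with no other change.

**Step 1**
Reactants: 1 4,5-dimethylresorcinol
Product: 2 2,4-dihydroxy-5,6-dimethylbenzaldehyde
Conditions: POCl3, DMF, MeCN, 0 °C → rt; then H2O, 50 °C
Reagents that add atoms: N,N-dimethylformamide CN(C)C=O; water O
Why: Vilsmeier–Haack formylation of the activated resorcinol should go at C6, para to one hydroxyl and ortho to the other as with orcinol, because C2 between the two hydroxyls is the more crowded site.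

**Step 2**
Reactants: 2 2,4-dihydroxy-5,6-dimethylbenzaldehyde
Product: 3 2-hydroxy-4-methoxy-5,6-dimethylbenzaldehyde
Conditions: MeI (1.05 equiv), K2CO3 (1.1 equiv), acetone, rt
Reagents that add atoms: iodomethane CI
Why: Williamson methylation with one equivalent of base should take only the 4-hydroxyl, since the 2-hydroxyl is held in a hydrogen bond to the formyl group and is the less nucleophilic one.

**Step 3**
Reactants: 3 2-hydroxy-4-methoxy-5,6-dimethylbenzaldehyde
Product: 4 2-(benzyloxy)-4-methoxy-5,6-dimethylbenzaldehyde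
Conditions: BnBr, K2CO3, DMF, 60 °C
Reagents that add atoms: benzyl bromide BrCc1ccccc1
Why: Williamson benzylation under more forcing conditions alkylates the remaining chelated phenol.

**Step 4**
Reactants: 4 2-(benzyloxy)-4-methoxy-5,6-dimethylbenzaldehyde
Product: 6 methyl 2-(benzyloxy)-4-methoxy-5,6-dimethylbenzoate, via crude carboxylic acid 5 (not isolated)
Conditions: NaClO2, NaH2PO4, 2-methyl-2-butene, t-BuOH/THF/H2O, rt; then MeI, K2CO3, DMF, rt
Reagents that add atoms: sodium chlorite [Na+].[O-]Cl=O; iodomethane CI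
Why: Pinnick oxidation (the alkene scavenges hypochlorite and protects the electron-rich ring) followed by SN2 esterification of the carboxylate, the reliable way to esterify a doubly ortho-substituted benzoic acid.

**Step 5**
Reactants: 6 methyl 2-(benzyloxy)-4-methoxy-5,6-dimethylbenzoate
Product: 7 8-(benzyloxy)-6-methoxy-5-methyl-3,4-dihydro-1H-isochromen-1-one
Conditions: LiN(i-Pr)2 (1.1 equiv), THF, −78 °C; CH2O (gas, from cracked paraformaldehyde), −78 °C → rt; aq. NH4Cl
Reagents that add atoms: formaldehyde C=O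
Why: Lateral lithiation of the ortho-toluate (only the 6-methyl group is conjugated with the ester) and addition of the benzylic anion to formaldehyde, with lactonisation of the alkoxide onto the ester in the flask, is the toluate-anion route to 3,4-dihydroisocoumarins.

**Step 6**
Reactants: 7 8-(benzyloxy)-6-methoxy-5-methyl-3,4-dihydro-1H-isochromen-1-one
Product: 8 6-(benzyloxy)-4-methoxy-3-methyl-2-vinylbenzoic acid
Conditions: LiN(i-Pr)2 (1.5 equiv), THF, −78 → 0 °C; then cold 1 M HCl to pH 3
Reagents that add atoms: none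
Why: Deprotonation at benzylic C4 gives the lactone dienolate, which should expel the carboxylate from C3 in an E1cB ring opening, the base-induced cleavage of 3,4-dihydroisocoumarins to ortho-alkenylbenzoic acids.

**Step 7**
Reactants: 2 2,4-dihydroxy-5,6-dimethylbenzaldehyde
Product: 9 2,4-bis(benzyloxy)-5,6-dimethylbenzaldehyde
Conditions: BnBr (2.4 equiv), K2CO3, DMF, 60 °C
Reagents that add atoms: benzyl bromide BrCc1ccccc1
Why: Williamson benzylation of both phenols, which must be masked because free phenols would quench the copper hydride and the copper alkyl of the key step.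

**Step 8**
Reactants: 9 2,4-bis(benzyloxy)-5,6-dimethylbenzaldehyde
Product: 10 2,4-bis(benzyloxy)-5,6-dimethylbenzoic acid
Conditions: NaClO2, NaH2PO4, 2-methyl-2-butene, t-BuOH/THF/H2O, rt
Reagents that add atoms: sodium chlorite [Na+].[O-]Cl=O
Why: Pinnick oxidation of the hindered aldehyde, with the alkene scavenger keeping hypochlorite off the electron-rich ring.

**Step 9**
Reactants: 10 2,4-bis(benzyloxy)-5,6-dimethylbenzoic acid; 11 allyl bromoacetate
Product: 12 allyl {[2,4-bis(benzyloxy)-5,6-dimethylbenzoyl]oxy}acetate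
Conditions: Cs2CO3, DMF, rt
Reagents that add atoms: none
Why: SN2 alkylation of the caesium carboxylate by the alpha-bromo ester makes the hindered aryl ester at oxygen, so the doubly ortho-substituted carbonyl never has to be attacked.

**Step 10**
Reactants: 12 allyl {[2,4-bis(benzyloxy)-5,6-dimethylbenzoyl]oxy}acetate
Product: 13 {[2,4-bis(benzyloxy)-5,6-dimethylbenzoyl]oxy}acetic acid
Conditions: Pd(PPh3)4 (3 mol%), morpholine, THF, rt; dilute HCl work-up
Reagents that add atoms: none
Why: Palladium-catalysed allyl transfer to morpholine through a pi-allyl complex (Tsuji–Trost type) frees the acid under neutral conditions that leave the benzyl ethers and the aryl ester alone.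

**Step 11**
Reactants: 13 {[2,4-bis(benzyloxy)-5,6-dimethylbenzoyl]oxy}acetic acid; 8 6-(benzyloxy)-4-methoxy-3-methyl-2-vinylbenzoic acid
Product: 15 6-(benzyloxy)-4-methoxy-3-methyl-2-vinylbenzoic {[2,4-bis(benzyloxy)-5,6-dimethylbenzoyl]oxy}acetic anhydride, via acid chloride 14 (not isolated)
Conditions: 13, (COCl)2, cat. DMF, CH2Cl2, 0 °C → rt, evaporate; then 8, N-methylmorpholine, THF, −20 → 0 °C; filter under argon, concentrate, use at once
Reagents that add atoms: none
Why: Acylation of the hindered carboxylate of 8 by the unhindered acid chloride 14 gives the mixed anhydride, and exchange to symmetric anhydrides is not expected because attack of the only carboxylate present at the aliphatic carbonyl merely regenerates 15.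

**Step 12**
Reactants: 15 6-(benzyloxy)-4-methoxy-3-methyl-2-vinylbenzoic {[2,4-bis(benzyloxy)-5,6-dimethylbenzoyl]oxy}acetic anhydride
Product: 17 [(3R,4S)-8-(benzyloxy)-3-hydroxy-6-methoxy-4,5-dimethyl-1-oxo-3,4-dihydro-1H-isochromen-3-yl]methyl 2,4-bis(benzyloxy)-5,6-dimethylbenzoate, via silyl ketal 16 (not isolated)
Conditions: Cu(OAc)2 (5 mol%), (S,S)-Ph-BPE (6 mol%), MeSiH(OMe)2 (1.5 equiv), THF, 0 °C → rt; then aq. citric acid/THF, rt
Reagents that add atoms: none
Why: Proposed new method: the bisphosphine copper hydride formed from Cu(OAc)2, (S,S)-Ph-BPE and the silane should add across the vinyl group with copper on the benzylic carbon and hydrogen on the terminal carbon (which becomes the C4 methyl group), and the benzylic copper should then add with retention to the nearer anhydride carbonyl, so that the C4–C3 bond closes the lactone ring and the copper lactolate is silylated by Si–H sigma-bond metathesis, which returns the copper hydride. The closest known reaction type is the copper hydride-catalysed enantioselective hydroacylation of aryl alkenes with carboxylic anhydrides, here made intramolecular so that the tetrahedral adduct, a six-membered acyloxy ketal, is kept instead of collapsing to a free ketone. The ring closes in the 6-exo-trig mode, C4 adding to the C3 carbonyl carbon with O2 and C1 already in the tether. C4 is set by the chiral bisphosphine in the hydrocupration, and C3 settles after hydrolysis by ring-chain equilibration to the lactol with axial hydroxyl trans to the C4 methyl group. The step needs hydrocupration to outrun hydride reduction of the anhydride and needs the copper alkyl to choose the aliphatic carbonyl: the vinyl group sits on an acceptor-substituted arene, attack at the aroyl carbonyl would need a four-membered ring, and the distal aryl ester is doubly ortho-substituted and out of reach. Over-reduction and epimerisation should be held back because the ketone stays masked as silyl ketal 16 until the mildly acidic work-up.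

**Step 13**
Reactants: 17 [(3R,4S)-8-(benzyloxy)-3-hydroxy-6-methoxy-4,5-dimethyl-1-oxo-3,4-dihydro-1H-isochromen-3-yl]methyl 2,4-bis(benzyloxy)-5,6-dimethylbenzoate
Product: 18 [(3R,4S)-3,8-dihydroxy-6-methoxy-4,5-dimethyl-1-oxo-3,4-dihydro-1H-isochromen-3-yl]methyl 2,4-dihydroxy-5,6-dimethylbenzoate
Conditions: H2 (1 atm), Pd/C (10% Pd on carbon), EtOAc, rt
Reagents that add atoms: none
Why: Hydrogenolysis of the three aryl benzyl ethers is neutral, so the lactol, the acyloxymethyl ester and the C4 centre (epimerisable only through the ring-opened ketone under base) should be untouched.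

**Compound list**

1 | 4,5-dimethylresorcinol (4,5-dimethylbenzene-1,3-diol) | Cc1cc(O)cc(O)c1C | starting material
2 | 2,4-dihydroxy-5,6-dimethylbenzaldehyde | O=Cc1c(O)cc(O)c(C)c1C | intermediate
3 | 2-hydroxy-4-methoxy-5,6-dimethylbenzaldehyde | O=Cc1c(O)cc(OC)c(C)c1C | intermediate
4 | 2-(benzyloxy)-4-methoxy-5,6-dimethylbenzaldehyde | O=Cc1c(OCc2ccccc2)cc(OC)c(C)c1C | intermediate
5 | 2-(benzyloxy)-4-methoxy-5,6-dimethylbenzoic acid | OC(=O)c1c(OCc2ccccc2)cc(OC)c(C)c1C | intermediate
6 | methyl 2-(benzyloxy)-4-methoxy-5,6-dimethylbenzoate | COC(=O)c1c(OCc2ccccc2)cc(OC)c(C)c1C | intermediate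
7 | 8-(benzyloxy)-6-methoxy-5-methyl-3,4-dihydro-1H-isochromen-1-one | O=C1OCCc2c(C)c(OC)cc(OCc3ccccc3)c12 | intermediate
8 | 6-(benzyloxy)-4-methoxy-3-methyl-2-vinylbenzoic acid | C=Cc1c(C)c(OC)cc(OCc2ccccc2)c1C(=O)O | intermediate
9 | 2,4-bis(benzyloxy)-5,6-dimethylbenzaldehyde | O=Cc1c(OCc2ccccc2)cc(OCc2ccccc2)c(C)c1C | intermediate
10 | 2,4-bis(benzyloxy)-5,6-dimethylbenzoic acid | OC(=O)c1c(OCc2ccccc2)cc(OCc2ccccc2)c(C)c1C | intermediate
11 | allyl bromoacetate | C=CCOC(=O)CBr | starting material
12 | allyl {[2,4-bis(benzyloxy)-5,6-dimethylbenzoyl]oxy}acetate | C=CCOC(=O)COC(=O)c1c(OCc2ccccc2)cc(OCc2ccccc2)c(C)c1C | intermediate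
13 | {[2,4-bis(benzyloxy)-5,6-dimethylbenzoyl]oxy}acetic acid | OC(=O)COC(=O)c1c(OCc2ccccc2)cc(OCc2ccccc2)c(C)c1C | intermediate
14 | {[2,4-bis(benzyloxy)-5,6-dimethylbenzoyl]oxy}acetyl chloride | ClC(=O)COC(=O)c1c(OCc2ccccc2)cc(OCc2ccccc2)c(C)c1C | intermediate
15 | 6-(benzyloxy)-4-methoxy-3-methyl-2-vinylbenzoic {[2,4-bis(benzyloxy)-5,6-dimethylbenzoyl]oxy}acetic anhydride | C=Cc1c(C)c(OC)cc(OCc2ccccc2)c1C(=O)OC(=O)COC(=O)c1c(OCc2ccccc2)cc(OCc2ccccc2)c(C)c1C | intermediate
16 | [(4S)-8-(benzyloxy)-3-{[dimethoxy(methyl)silyl]oxy}-6-methoxy-4,5-dimethyl-1-oxo-3,4-dihydro-1H-isochromen-3-yl]methyl 2,4-bis(benzyloxy)-5,6-dimethylbenzoate (C3 epimers, configuration at C3 not controlled) | COc1cc(OCc3ccccc3)c2c(c1C)[C@H](C)C(O[Si](C)(OC)OC)(COC(=O)c1c(OCc3ccccc3)cc(OCc3ccccc3)c(C)c1C)OC2=O | intermediate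
17 | [(3R,4S)-8-(benzyloxy)-3-hydroxy-6-methoxy-4,5-dimethyl-1-oxo-3,4-dihydro-1H-isochromen-3-yl]methyl 2,4-bis(benzyloxy)-5,6-dimethylbenzoate | COc1cc(OCc3ccccc3)c2c(c1C)[C@H](C)[C@](O)(COC(=O)c1c(OCc3ccccc3)cc(OCc3ccccc3)c(C)c1C)OC2=O | intermediate
18 | [(3R,4S)-3,8-dihydroxy-6-methoxy-4,5-dimethyl-1-oxo-3,4-dihydro-1H-isochromen-3-yl]methyl 2,4-dihydroxy-5,6-dimethylbenzoate | COc1cc(O)c2c(c1C)[C@H](C)[C@](O)(COC(=O)c1c(O)cc(O)c(C)c1C)OC2=O | target

Total step count: 13. Longest linear sequence: 9 steps (steps 1, 2, 3, 4, 5, 6, 11, 12, 13).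

**Steps most likely to fail**

Step 12 (proposed new method). What may go wrong: hydride attack on an anhydride carbonyl outrunning hydrocupration of the twisted vinyl group (it lies between a methyl group and the aroyl carbonyl); hydrocupration with the opposite regiochemistry; or ring opening of the copper lactolate to the enolisable ketone, followed by over-reduction or loss of configuration at C4. The fallback uses known chemistry (auxiliary-controlled enolate methylation, then diazoketone O–H insertion), sets out from crude acid 5 and acid 10 and returns at target 18. Acid 5 is benzylated (BnBr, K2CO3, DMF) to benzyl 2-(benzyloxy)-4-methoxy-5,6-dimethylbenzoate F1. Lateral lithiation (LiN(i-Pr)2, THF, −78 °C) and CO2 give {3-(benzyloxy)-2-[(benzyloxy)carbonyl]-5-methoxy-6-methylphenyl}acetic acid F2. Coupling with (S)-4-benzyl-2-oxazolidinone (DCC, DMAP, CH2Cl2) gives benzyl 2-(benzyloxy)-6-{2-[(4S)-4-benzyl-2-oxo-1,3-oxazolidin-3-yl]-2-oxoethyl}-4-methoxy-5-methylbenzoate F3. NaN(SiMe3)2 then MeI at −78 °C should methylate the Z-enolate on the face away from the auxiliary benzyl group to give benzyl 2-(benzyloxy)-6-{(2S)-1-[(4S)-4-benzyl-2-oxo-1,3-oxazolidin-3-yl]-1-oxopropan-2-yl}-4-methoxy-5-methylbenzoate F4. LiOH/H2O2 (THF/H2O, 0 °C) frees (2S)-2-{3-(benzyloxy)-2-[(benzyloxy)carbonyl]-5-methoxy-6-methylphenyl}propanoic acid F5. Oxalyl chloride with catalytic DMF gives benzyl 2-(benzyloxy)-6-[(2S)-1-chloro-1-oxopropan-2-yl]-4-methoxy-5-methylbenzoate F6, and diazomethane in ether at 0 °C gives benzyl 2-(benzyloxy)-6-[(2S)-4-diazo-3-oxobutan-2-yl]-4-methoxy-5-methylbenzoate F7. Rh2(OAc)4-catalysed O–H insertion into acid 10 (CH2Cl2, rt) gives benzyl 2-(benzyloxy)-6-[(2S)-4-{[2,4-bis(benzyloxy)-5,6-dimethylbenzoyl]oxy}-3-oxobutan-2-yl]-4-methoxy-5-methylbenzoate F8. Hydrogenolysis (H2, Pd/C, EtOAc) removes all four benzyl groups and the freed keto acid should close to lactol 18.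

Step 11. What may go wrong: loss of HCl from acid chloride 14 to an acyloxyketene in the presence of the amine, or exchange of the mixed anhydride into the two symmetric anhydrides while it is concentrated. The fallback sets out from 8 and 13 and returns at 15, with the roles of the two acids exchanged. Acid 8 is converted with oxalyl chloride and catalytic DMF (CH2Cl2, 0 °C) into 6-(benzyloxy)-4-methoxy-3-methyl-2-vinylbenzoyl chloride F9, which has no alpha hydrogen. Addition of acid 13 and N-methylmorpholine in toluene at 0 °C and filtration give a solution of 15 that is taken into step 12 without concentration.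

Step 6. What may go wrong: addition of the amide base to the lactone carbonyl, or failure of the C4 anion to expel the carboxylate because the C3–O2 bond overlaps poorly with the benzylic orbital in the half-chair. The fallback sets out from ester 6 and returns at acid 8, replacing the lactone route by aminomethylation and Hofmann elimination. The lateral anion of 6 (LiN(i-Pr)2, THF, −78 °C) is trapped with dimethyl(methylene)ammonium iodide to give methyl 2-(benzyloxy)-6-[2-(dimethylamino)ethyl]-4-methoxy-5-methylbenzoate F10. MeI in acetonitrile gives 2-[3-(benzyloxy)-5-methoxy-2-(methoxycarbonyl)-6-methylphenyl]-N,N,N-trimethylethanaminium iodide F11, which with K2CO3 at 60 °C should eliminate trimethylamine to give methyl 6-(benzyloxy)-4-methoxy-3-methyl-2-vinylbenzoate F12. Hydrolysis of the hindered ester (KOH, DMSO/H2O, 80 °C) gives 8.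

**Further compounds**

F1 | step 12 | benzyl 2-(benzyloxy)-4-methoxy-5,6-dimethylbenzoate | O=C(OCc1ccccc1)c1c(OCc2ccccc2)cc(OC)c(C)c1C
F2 | step 12 | {3-(benzyloxy)-2-[(benzyloxy)carbonyl]-5-methoxy-6-methylphenyl}acetic acid | COc1cc(OCc2ccccc2)c(C(=O)OCc2ccccc2)c(c1C)CC(=O)O
F3 | step 12 | benzyl 2-(benzyloxy)-6-{2-[(4S)-4-benzyl-2-oxo-1,3-oxazolidin-3-yl]-2-oxoethyl}-4-methoxy-5-methylbenzoate | COc1cc(OCc2ccccc2)c(C(=O)OCc2ccccc2)c(c1C)CC(=O)N1C(=O)OC[C@@H]1Cc1ccccc1
F4 | step 12 | benzyl 2-(benzyloxy)-6-{(2S)-1-[(4S)-4-benzyl-2-oxo-1,3-oxazolidin-3-yl]-1-oxopropan-2-yl}-4-methoxy-5-methylbenzoate | COc1cc(OCc2ccccc2)c(C(=O)OCc2ccccc2)c(c1C)[C@H](C)C(=O)N1C(=O)OC[C@@H]1Cc1ccccc1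
F5 | step 12 | (2S)-2-{3-(benzyloxy)-2-[(benzyloxy)carbonyl]-5-methoxy-6-methylphenyl}propanoic acid | COc1cc(OCc2ccccc2)c(C(=O)OCc2ccccc2)c(c1C)[C@H](C)C(=O)O
F6 | step 12 | benzyl 2-(benzyloxy)-6-[(2S)-1-chloro-1-oxopropan-2-yl]-4-methoxy-5-methylbenzoate | COc1cc(OCc2ccccc2)c(C(=O)OCc2ccccc2)c(c1C)[C@H](C)C(=O)Cl
F7 | step 12 | benzyl 2-(benzyloxy)-6-[(2S)-4-diazo-3-oxobutan-2-yl]-4-methoxy-5-methylbenzoate | COc1cc(OCc2ccccc2)c(C(=O)OCc2ccccc2)c(c1C)[C@H](C)C(=O)C=[N+]=[N-]
F8 | step 12 | benzyl 2-(benzyloxy)-6-[(2S)-4-{[2,4-bis(benzyloxy)-5,6-dimethylbenzoyl]oxy}-3-oxobutan-2-yl]-4-methoxy-5-methylbenzoate | COc1cc(OCc2ccccc2)c(C(=O)OCc2ccccc2)c(c1C)[C@H](C)C(=O)COC(=O)c1c(OCc2ccccc2)cc(OCc2ccccc2)c(C)c1C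
F9 | step 11 | 6-(benzyloxy)-4-methoxy-3-methyl-2-vinylbenzoyl chloride | C=Cc1c(C)c(OC)cc(OCc2ccccc2)c1C(=O)Cl
F10 | step 6 | methyl 2-(benzyloxy)-6-[2-(dimethylamino)ethyl]-4-methoxy-5-methylbenzoate | COC(=O)c1c(OCc2ccccc2)cc(OC)c(C)c1CCN(C)C
F11 | step 6 | 2-[3-(benzyloxy)-5-methoxy-2-(methoxycarbonyl)-6-methylphenyl]-N,N,N-trimethylethanaminium iodide | COC(=O)c1c(OCc2ccccc2)cc(OC)c(C)c1CC[N+](C)(C)C.[I-]
F12 | step 6 | methyl 6-(benzyloxy)-4-methoxy-3-methyl-2-vinylbenzoate | COC(=O)c1c(OCc2ccccc2)cc(OC)c(C)c1C=C
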